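**Retrosynthetic overview**
- The methyl ester and the free phenol of the side-chain ring are kept masked as a saturated δ-lactone (chroman-2-one), and the coumarin 7-OH as a silyl ether. Both masks are released together by basic methanolysis in the last step.
- The strategy rests on the coumarin C3=C4 bond in the pyranone ring O1–C2–C3–C4–C4a–C8a: C4 carries only H and C3 only the aryl ether oxygen, so this alkene is cut by ring-closing metathesis to a 2-vinylaryl 2-aryloxyacrylate.
- The ester O1–C2 of that precursor is cut to a 2-vinylphenol (from 2,4-dihydroxy-5-methoxybenzaldehyde by 4-O-silylation and Wittig methylenation) and a 2-aryloxyacrylic acid.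
- The acid comes from hydrogenated umbelliferone and tert-butyl 2,3-dibromopropanoate by a substitution–elimination cascade, followed by tert-butyl ester acidolysis.
- Ring order: the saturated lactone ring is carried from umbelliferone, the pyranone ring of the coumarin is the only ring formed (step 7), and the saturated lactone is opened last.

Key step: step 7

Remark: the target has no stereocentre and its only non-aromatic C=C is endocyclic, so no stereocontrol is needed; tert-butyl 2,3-dibromopropanoate is taken as a catalogue reagent.

**Step 1**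
Reactants: 1 umbelliferone (7-hydroxy-2H-chromen-2-one)
Product: 2 7-hydroxychroman-2-one
Conditions: H2 (1–3 atm), 10% Pd/C, AcOH, 50 °C
Reagents that add atoms: none
Why: Heterogeneous catalytic hydrogenation should saturate the conjugated lactone C3=C4 while the benzenoid ring stays inert at low pressure, and acetic acid as solvent keeps the aryl-ester lactone from solvolysis.

**Step 2**
Reactants: 2 7-hydroxychroman-2-one; 3 tert-butyl 2,3-dibromopropanoate (racemic)
Product: 7 tert-butyl 2-[(2-oxochroman-7-yl)oxy]acrylate, via tert-butyl 2-bromoacrylate 4 (not isolated), via β-aryloxy α-bromo ester 5 (not isolated), via bis(aryloxy)propanoate 6 (not isolated)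
Conditions: 3 (1.2 equiv), K2CO3 (3 equiv), acetone, reflux
Reagents that add atoms: none
Why: This is a base-mediated elimination–addition–substitution–elimination cascade in which carbonate removes HBr from 3 to give 4, the phenoxide of 2 adds oxa-Michael to give 5, a second phenoxide displaces the activated α-bromide (Williamson SN2) to give 6, and E1cB loss of the β-aryloxide (2 itself, which re-enters) leaves the α-aryloxy acrylate, while anhydrous carbonate in acetone should spare the lactone and the tert-butyl ester.

**Step 3**
Reactants: 7 tert-butyl 2-[(2-oxochroman-7-yl)oxy]acrylate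
Product: 8 2-[(2-oxochroman-7-yl)oxy]acrylic acid
Conditions: TFA, CH2Cl2, 0 °C → rt
Reagents that add atoms: none
Why: Acidolysis of the tert-butyl ester (loss of the tert-butyl cation as isobutene) frees the acid without water or nucleophile, so the lactone should survive and the enol ether, whose protonation is disfavoured by the adjacent carboxyl, should not hydrolyse.

**Step 4**
Reactants: 9 2,4-dihydroxy-5-methoxybenzaldehyde
Product: 10 4-[(tert-butyldimethylsilyl)oxy]-2-hydroxy-5-methoxybenzaldehyde
Conditions: TBSCl (1.05 equiv), imidazole (2 equiv), CH2Cl2, 0 °C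
Reagents that add atoms: tert-butyldimethylsilyl chloride, CC(C)(C)[Si](C)(C)Cl
Why: Selective O-silylation is expected at the 4-OH, the more acidic and accessible phenol, because the 2-OH is held in an intramolecular hydrogen bond to the aldehyde.

**Step 5**
Reactants: 10 4-[(tert-butyldimethylsilyl)oxy]-2-hydroxy-5-methoxybenzaldehyde
Product: 11 5-[(tert-butyldimethylsilyl)oxy]-4-methoxy-2-vinylphenol
Conditions: Ph3PCH3Br (2.3 equiv), NaHMDS (2.2 equiv), THF, 0 °C; then 10, 0 °C → rt; aq NH4Cl; used at once
Reagents that add atoms: methyltriphenylphosphonium bromide, C[P+](c1ccccc1)(c1ccccc1)c1ccccc1.[Br-]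
Why: Wittig methylenation of a salicylaldehyde, in which one equivalent of ylide is spent on the phenol and the second converts the aldehyde into the vinyl group, and the ylide, free of alkoxide and amide base, should leave the aryl silyl ether in place.

**Step 6**
Reactants: 8 2-[(2-oxochroman-7-yl)oxy]acrylic acid; 11 5-[(tert-butyldimethylsilyl)oxy]-4-methoxy-2-vinylphenol
Product: 12 5-[(tert-butyldimethylsilyl)oxy]-4-methoxy-2-vinylphenyl 2-[(2-oxochroman-7-yl)oxy]acrylate
Conditions: DCC (1.1 equiv), DMAP (0.1 equiv), CH2Cl2, 0 °C → rt
Reagents that add atoms: none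
Why: Steglich esterification acylates the phenol through the acylpyridinium under neutral conditions that should leave the silyl ether, the lactone, the styrene and the enol ether untouched.

**Step 7**
Reactants: 12 5-[(tert-butyldimethylsilyl)oxy]-4-methoxy-2-vinylphenyl 2-[(2-oxochroman-7-yl)oxy]acrylate
Product: 13 7-[(tert-butyldimethylsilyl)oxy]-6-methoxy-3-[(2-oxochroman-7-yl)oxy]-2H-chromen-2-one
Conditions: Grubbs 2nd-generation catalyst (10 mol %, two portions), toluene (0.005 M), 80 °C, Ar sparge
Reagents that add atoms: none
Why: The ruthenium alkylidene should exchange onto the electron-rich styrene terminus, the resulting aryl-bound benzylidene adds [2+2] to the tethered CH2=C(OAr) unit with ruthenium on the CH2 carbon, and cycloreversion of the ruthenacyclobutane releases the coumarin and Ru=CH2, which carries the chain with loss of ethene. The closest known reaction is the ring-closing metathesis of 2-vinylaryl acrylates and methacrylates to coumarins, here with an oxygen in place of the α-methyl group. The pyranone ring closes as a six-membered ring by joining C3 to C4 through the intramolecular metathesis, which needs the s-cis ester rotamer, accessible for an aryl ester at 80 °C. No stereocentre is formed and the new alkene is held cis by the ring. The selectivity needed is ring closure over intermolecular styrene homocoupling, which high dilution, the reversibility of stilbene formation with a second-generation catalyst, the reluctance of the 1,1-disubstituted donor–acceptor acrylate to homodimerise and the gain of the conjugated coumarin should secure. The fully substituted enol-ether carbon cannot become a Fischer carbene in the productive regiochemistry, and the silyl ether, both lactone carbonyls and the aryl ethers are inert to the catalyst.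

**Step 8**
Reactants: 13 7-[(tert-butyldimethylsilyl)oxy]-6-methoxy-3-[(2-oxochroman-7-yl)oxy]-2H-chromen-2-one
Product: 15 methyl 3-{2-hydroxy-4-[(7-hydroxy-6-methoxy-2-oxo-2H-chromen-3-yl)oxy]phenyl}propanoate (target), via desilylated lactone 14 (not isolated)
Conditions: K2CO3 (3 equiv), MeOH, 0 °C → rt; then 1 M HCl to pH 4, 0 °C
Reagents that add atoms: methanol, CO
Why: Basic methanolysis should cleave the aryl silyl ether (good 7-coumarinolate leaving group) and transesterify the saturated aryl-ester lactone to the methyl ester and phenoxide, while the coumarin lactone, deactivated by its 7-phenoxide and able at most to open reversibly to a cis-cinnamate that recloses on mild acidification, is retained.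

**Compound list**
1 | umbelliferone (7-hydroxy-2H-chromen-2-one) | O=c1ccc2ccc(O)cc2o1 | starting material
2 | 7-hydroxychroman-2-one | O=C1CCc2ccc(O)cc2O1 | intermediate
3 | tert-butyl 2,3-dibromopropanoate (racemic) | CC(C)(C)OC(=O)C(Br)CBr | starting material
4 | tert-butyl 2-bromoacrylate | C=C(Br)C(=O)OC(C)(C)C | intermediate
5 | tert-butyl 2-bromo-3-[(2-oxochroman-7-yl)oxy]propanoate (racemic) | CC(C)(C)OC(=O)C(Br)COc1ccc2CCC(=O)Oc2c1 | intermediate
6 | tert-butyl 2,3-bis[(2-oxochroman-7-yl)oxy]propanoate (racemic) | CC(C)(C)OC(=O)C(COc1ccc2CCC(=O)Oc2c1)Oc1ccc2CCC(=O)Oc2c1 | intermediate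
7 | tert-butyl 2-[(2-oxochroman-7-yl)oxy]acrylate | C=C(Oc1ccc2CCC(=O)Oc2c1)C(=O)OC(C)(C)C | intermediate
8 | 2-[(2-oxochroman-7-yl)oxy]acrylic acid | C=C(Oc1ccc2CCC(=O)Oc2c1)C(=O)O | intermediate
9 | 2,4-dihydroxy-5-methoxybenzaldehyde | COc1cc(C=O)c(O)cc1O | starting material
10 | 4-[(tert-butyldimethylsilyl)oxy]-2-hydroxy-5-methoxybenzaldehyde | COc1cc(C=O)c(O)cc1O[Si](C)(C)C(C)(C)C | intermediate
11 | 5-[(tert-butyldimethylsilyl)oxy]-4-methoxy-2-vinylphenol | C=Cc1cc(OC)c(O[Si](C)(C)C(C)(C)C)cc1O | intermediate
12 | 5-[(tert-butyldimethylsilyl)oxy]-4-methoxy-2-vinylphenyl 2-[(2-oxochroman-7-yl)oxy]acrylate | C=Cc1cc(OC)c(O[Si](C)(C)C(C)(C)C)cc1OC(=O)C(=C)Oc1ccc2CCC(=O)Oc2c1 | intermediate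
13 | 7-[(tert-butyldimethylsilyl)oxy]-6-methoxy-3-[(2-oxochroman-7-yl)oxy]-2H-chromen-2-one | COc1cc2cc(Oc3ccc4CCC(=O)Oc4c3)c(=O)oc2cc1O[Si](C)(C)C(C)(C)C | intermediate
14 | 7-hydroxy-6-methoxy-3-[(2-oxochroman-7-yl)oxy]-2H-chromen-2-one | COc1cc2cc(Oc3ccc4CCC(=O)Oc4c3)c(=O)oc2cc1O | intermediate
15 | methyl 3-{2-hydroxy-4-[(7-hydroxy-6-methoxy-2-oxo-2H-chromen-3-yl)oxy]phenyl}propanoate | COC(=O)CCc1ccc(Oc2cc3cc(OC)c(O)cc3oc2=O)cc1O | target

**Total step count:** 8
**Longest linear sequence:** 6 steps (steps 1, 2, 3, 6, 7, 8)

**Steps most likely to fail**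

1. Step 7. The metathesis at the 1,1-disubstituted, oxygen-bearing acrylate may be too slow, so that the catalyst decays while the styrene ends couple intermolecularly to stilbene oligomers. The fallback sets out from 2 and 10 and returns at 13, forming C3=C4 by condensation instead of metathesis. Phenol 2 would be O-alkylated with tert-butyl bromoacetate (K2CO3, acetone, reflux) to tert-butyl 2-[(2-oxochroman-7-yl)oxy]acetate F1. TFA in CH2Cl2 would free 2-[(2-oxochroman-7-yl)oxy]acetic acid F2. DCC/DMAP would couple F2 to the phenol of salicylaldehyde 10 to give 5-[(tert-butyldimethylsilyl)oxy]-2-formyl-4-methoxyphenyl 2-[(2-oxochroman-7-yl)oxy]acetate F3. DBU in MeCN should then close the pyranone ring by intramolecular aldol addition of the ester enolate to the formyl group and dehydration (Perkin/Knoevenagel-type coumarin synthesis), giving 13.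

2. Step 2. The cascade may stall at the bis(aryloxy) adduct or divert to the β-aryloxy acrylate, and the phenoxide may open the lactone of a second molecule and oligomerise. The fallback sets out from 2 and returns at 7, building the α-aryloxy acrylate by O–H insertion and olefination. tert-Butyl diethylphosphonoacetate would be converted by diazo transfer (NaH, p-ABSA, THF) into tert-butyl 2-diazo-2-(diethoxyphosphoryl)acetate F4. Rh2(OAc)4-catalysed carbenoid O–H insertion into phenol 2 (toluene, 80 °C) would give tert-butyl 2-(diethoxyphosphoryl)-2-[(2-oxochroman-7-yl)oxy]acetate F5. Horner–Wadsworth–Emmons methylenation with paraformaldehyde (LiCl, DBU, MeCN) should then deliver 7.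

3. Step 5. The electron-rich 2-vinylphenol may polymerise or oxidise on isolation, and the free phenoxide present during the Wittig reaction may cause migration or loss of the aryl silyl group. The fallback sets out from 10 and 8 and returns at 12, so that no free vinylphenol is handled. Salicylaldehyde 10 would first be esterified with acid 8 (DCC, DMAP, CH2Cl2) to 5-[(tert-butyldimethylsilyl)oxy]-2-formyl-4-methoxyphenyl 2-[(2-oxochroman-7-yl)oxy]acrylate F6. The aldehyde would then be methylenated under neutral rhodium catalysis (RhCl(PPh3)3 cat., TMSCHN2, PPh3, 2-propanol, THF, rt), which is aldehyde-selective and tolerates esters, to give 12. The donor-substituted acrylate is a poor dipolarophile and should not compete for the diazo reagent.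

**Further compounds**
F1 | step 7 | tert-butyl 2-[(2-oxochroman-7-yl)oxy]acetate | CC(C)(C)OC(=O)COc1ccc2CCC(=O)Oc2c1
F2 | step 7 | 2-[(2-oxochroman-7-yl)oxy]acetic acid | OC(=O)COc1ccc2CCC(=O)Oc2c1
F3 | step 7 | 5-[(tert-butyldimethylsilyl)oxy]-2-formyl-4-methoxyphenyl 2-[(2-oxochroman-7-yl)oxy]acetate | COc1cc(C=O)c(OC(=O)COc2ccc3CCC(=O)Oc3c2)cc1O[Si](C)(C)C(C)(C)C
F4 | step 2 | tert-butyl 2-diazo-2-(diethoxyphosphoryl)acetate | CCOP(=O)(OCC)C(=[N+]=[N-])C(=O)OC(C)(C)C
F5 | step 2 | tert-butyl 2-(diethoxyphosphoryl)-2-[(2-oxochroman-7-yl)oxy]acetate (racemic) | CCOP(=O)(OCC)C(Oc1ccc2CCC(=O)Oc2c1)C(=O)OC(C)(C)C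
F6 | step 5 | 5-[(tert-butyldimethylsilyl)oxy]-2-formyl-4-methoxyphenyl 2-[(2-oxochroman-7-yl)oxy]acrylate | C=C(Oc1ccc2CCC(=O)Oc2c1)C(=O)Oc1cc(O[Si](C)(C)C(C)(C)C)c(OC)cc1C=O
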